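The earlier runs and the new flask come from a simulation with made-up constants; the scatter is artificial.

Read the flask in percent of the substrate charged. In that unit Friday's run at 0.42 M and Sunday's at 0.66 M lie on one curve: at 80.0 s substrate reads 51 % and 48 %, and target 32 % and 35 %, against a scatter of 2 percentage points. So pool both runs for the new flask.

| flask | substrate | remark | time |
|---|---|---|---|
| Friday's | 0.42 M | run made earlier |  |
| Sunday's | 0.66 M | run made earlier |  |
| flask | 0.30 M |  | 2.0 min |

| run | time / s | target / % | isomer of the product A / % | substrate / % |
|---|---|---|---|---|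
| Friday's | 10.0 | 8 | 0 | 89 |
| Friday's | 20.0 | 17 | 3 | 76 |
| Friday's | 40.0 | 29 | 5 | 63 |
| Friday's | 80.0 | 32 | 11 | 51 |
| Sunday's | 10.0 | 11 | 1 | 91 |
| Sunday's | 20.0 | 17 | 1 | 81 |
| Sunday's | 30.0 | 24 | 0 | 71 |
| Sunday's | 50.0 | 33 | 9 | 55 |
| Sunday's | 80.0 | 35 | 9 | 48 |

(scatter of a reading: 2 percentage points)

1. ratio of target to isomer of the product A at 2.0 s
2. ratio of target to isomer of the product A at 15 s
3. ratio of target to isomer of the product A at 2.0 min
4. which of target and isomer of the product A there is more of at 2.0 min

Compare two amounts: late target and late isomer of the product A. Early pairs are no use, since Sunday's isomer of the product A reads 0 % at 30.0 s, inside the scatter. Later it reads 9 % at 50.0 s and 9 % at 80.0 s, while target goes from 33 % to 35 %, and Friday's run gives 11 % at 80.0 s. So freeze the ratio and average these three late readings: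

c(target) / c(isomer of the product A) = 33.3 % / 9.67 % = 3.45

Call this reading the late ratio. It carries the scatter of the isomer readings, and holding it constant up to 2.0 min is my assumption. My reckoning for 2.0 min is this ratio, with target ahead. I give no early ratios of my own.

The forecast gives 165 (90 to 300) at 2.0 s, 20 (11 to 36) at 15 s and 1.7 (1.3 to 2.4) at 2.0 min, with target ahead. Of the isomer it says “so it comes from target rather than directly from substrate”. Its late ratio is lower than mine.

The flask gives 132, 18.4 and 3.76, with 39.0 % target against 10.4 % isomer of the product A.

    substrate ⇌ target (K = 1.20, k = 0.0120 s⁻¹)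
    isomer of the product A ⇌ isomer of the product B (K = 1.40, k = 0.00180 s⁻¹)
    target ⇌ isomer of the product A (K = 0.320, k = 0.00740 s⁻¹)
    isomer of the product B ⇌ substrate (k = 0.00370 s⁻¹)

In this flask target to isomer of the product A runs both ways: up to 2.0 min its backward turnover is 59 % of the forward one. The flask's ratio goes from 5.58 at 1.00 min through 3.76 at 2.0 min to 3.13 at 20.0 min, so it does not hold still as I assumed; my reckoning for 2.0 min was 3.45.

For the neighbour flask charged with 0.75 M, percent readings carry over, so the late ratio again gives 3.45 at 2.0 min. The computed ratio there is 3.76, with 10.4 % isomer of the product A.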